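In a one-step world starting material simply becomes target, and one flask differs from another in how far along it is. Two chemists argue at the board over whether that world is enough here.

| flask | starting material | protic impurity | enzyme | remark | time |
|---|---|---|---|---|---|
| dusk | 34 mM | 0.39 mM | 3.4 µM | run made earlier |  |
| autumn | 34 mM | 1.5 mM | 3.4 µM | run made earlier |  |
| violet | 34 mM | 0.300 mM | 3.4 µM |  | 4.0 h |
| grey | 34 mM | 0.500 mM | 3.4 µM |  | 4.0 h |
| ochre | 34 mM | 0.600 mM | 3.4 µM |  | 4.0 h |
| amber | 34 mM | 1.00 mM | 3.4 µM |  | 4.0 h |

- dusk (time / h: target / %): 0.667: 52.3; 1.33: 82.7; 2.00: 94.2; 3.00: 97.8
- autumn (time / h: target / %): 0.667: 51.7; 1.33: 80.7; 2.00: 91.4; 3.00: 94.5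

(standard deviation of a reading: 0.3 percentage points)

- "hardly changes" means that all values lie within two and a half points (for a concentration: within two and a half percent of the largest)

- amount of target at the end, in percent of the starting material charged for violet, grey, ochre, amber, in this order
- the shape of the row from first to last (hardly changes / falls, then rises / falls all the way / rises, then falls / rises all the way)

Ines holds the one-step view: protic impurity slows the enzyme, so autumn is merely late. What is missing then shrinks by a steady factor each hour. She takes that factor from the last hour of each run and reaches, at 4.0 h, 99.2% for dusk and 96.5% for autumn. A straight line through these two in the impurity charge gives 99.4% for violet, which lies just outside the two charges, and 97.7% for amber.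

Tom points to the first reading, where the two runs stand just 0.6 percentage points apart, while at 3.00 h they stand 3.3 points apart. He reads that later gap as a loss, not lateness, and defines the toll T, the molecules of starting material lost per molecule of protic impurity charged. As a reading, with the scatter of the two runs in it, T is the gap times the starting charge, divided by the extra impurity: 1.01.

The forecast is his: 98.9%, 98.3%, 98%, 96.8%, shape "hardly changes", since “each impurity molecule costs about one molecule of material”. The two part at amber, by 0.90 points against a scatter of 0.3 points.

The flask gives 98.9%, 98.3%, 98.0%, 96.8%, shape "hardly changes", so Tom's row stands.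

    starting material + enzyme ⇌ complex (K = 61.0 L mol⁻¹, k = 1.40 × 10⁷ L mol⁻¹ h⁻¹)
    complex → enzyme + target (k = 14000 h⁻¹)
    starting material + protic impurity → quenched substrate (k = 310 L mol⁻¹ h⁻¹)
    2 enzyme → spent catalyst (k = 63000 L mol⁻¹ h⁻¹)

Ines comes nearer at the violet end, where she misses by 0.50 points, against 0.90 points in amber; violet holds 0.882% quenched substrate at 4.0 h. Protic impurity is the limiting reagent of this loss, with 0.041% of amber's charge left. In amber, T puts the loss at 2.97% of the starting material, and with 0.22% unconverted that reckons to 96.8%. In grey, T puts the loss at 1.49%, and the flask holds 1.47% quenched substrate.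

The readings are simulated with constants of no real substance; scatter was added.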